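## Retrosynthetic overview
1. Pieces: ring A ketone 1 and geranyl bromide 2 (joined as 3) and ring B aldehyde 4. The open-chain aldol 5 and chalcone 6 lead to target 7.
2. 7 ⇒ 6: break O1–C2 of ring C. Forward, this is a catalytic 6-endo oxa-Michael closure of the unprotected 2',6'-dihydroxychalcone (the chalcone isomerase step), selective for one enantioface and one phenol, and run last.
3. 6 ⇒ 3 + 4: break Cα=Cβ (Claisen–Schmidt condensation).
4. 3 ⇒ 1 + 2: break aryl C3'–C1'' (prenyltransferase-like C-geranylation, done while the two free ring positions are still equivalent).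
5. Ring order: rings A and B are bought. Ring C is the only ring made, and it closes in the final step, which also sets C2. No protecting groups are used.

The thiourea pseudoenantiomer that leads to the 2S series is assigned by CD and chiral HPLC on the first run, and the quinine- and quinidine-derived forms are equally available.

## Route

Step 1
Reactants: 1 2',6'-dihydroxy-4'-methoxyacetophenone; 2 geranyl bromide [(2E)-1-bromo-3,7-dimethylocta-2,6-diene]
Product: 3 3'-geranyl-2',6'-dihydroxy-4'-methoxyacetophenone
Conditions: KOH (1.1 equiv), MeOH, 0 °C to rt, 16 h (1 in 1.5-fold excess, surplus recovered; 2 added slowly)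
Reagents that add atoms: none
Why: Prenyltransferase-like phenoxide C-alkylation, in which the phloroglucinol-type phenoxide of 1, hydrogen-bonded at oxygen by the protic solvent, attacks the primary allylic bromide through carbon by SN2; the two free ring positions of 1 are equivalent, so only one mono-C-geranyl product can form, the 2E alkene is untouched and no stereocentre is created.

Step 2
Reactants: 3 3'-geranyl-2',6'-dihydroxy-4'-methoxyacetophenone; 4 3,4-dimethoxybenzaldehyde (veratraldehyde)
Product: 6 (E)-3'-geranyl-2',6'-dihydroxy-3,4,4'-trimethoxychalcone, via aldol adduct 5 (not isolated)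
Conditions: KOH (50% aq, 20 equiv), EtOH, Ar, rt, 48 h; then ice-cold 1 M HCl to pH 4, fast extraction, crystallisation or short acid-washed SiO2 column
Reagents that add atoms: none
Why: Claisen–Schmidt aldol condensation, in which the methyl ketone enolate adds to the non-enolisable aldehyde and the adduct loses water by E1cB to give the conjugated E-enone; the strong base holds the product as its ring-open phenolate, so cold acidification releases the chalcone before it can close to racemic flavanone, and no stereocentre remains.

Step 3
Reactants: 6 (E)-3'-geranyl-2',6'-dihydroxy-3,4,4'-trimethoxychalcone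
Product: 7 (2S)-6-geranyl-5-hydroxy-7,3',4'-trimethoxyflavanone (CNP0310479.1)
Conditions: N-[3,5-bis(trifluoromethyl)phenyl]-N'-(6'-methoxycinchonan-9-yl)thiourea (C29H28F6N4OS, 10 mol %; 9-epi-quinine or 9-epi-quinidine series, the pseudoenantiomer that gives the 2S product), toluene (0.05 M), −25 °C, 72 h; AcOH quench, cold SiO2 plug, chromatography
Reagents that add atoms: none
Why: Proposed new method: a small-molecule copy of chalcone isomerase in which the thiourea NH pair binds the enone carbonyl (already chelated by the geranyl-buttressed, less acidic 2'-OH) while the quinuclidine nitrogen takes the proton of the unhindered, more acidic 6'-OH and steers that oxygen onto the Si face of C-β in a 6-endo-trig intramolecular oxa-Michael addition, so one event fixes both the 6-geranyl regiochemistry and the 2S centre, with low temperature and the non-polar solvent suppressing uncatalysed closure and retro-Michael racemisation; the closest known reaction type is the bifunctional cinchona thiourea-catalysed enantioselective cyclisation of 2'-hydroxychalcones (and their α-carboxylate-activated analogues) to flavanones, and the new element is the choice between two non-equivalent phenols.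

## Compound list
1 | 2',6'-dihydroxy-4'-methoxyacetophenone [1-(2,6-dihydroxy-4-methoxyphenyl)ethan-1-one] | CC(=O)c1c(O)cc(OC)cc1O | starting material
2 | geranyl bromide [(2E)-1-bromo-3,7-dimethylocta-2,6-diene] | CC(C)=CCC/C(C)=C/CBr | starting material
3 | 1-{3-[(2E)-3,7-dimethylocta-2,6-dien-1-yl]-2,6-dihydroxy-4-methoxyphenyl}ethan-1-one | CC(=O)c1c(O)cc(OC)c(C/C=C(\C)CCC=C(C)C)c1O | intermediate
4 | 3,4-dimethoxybenzaldehyde (veratraldehyde) | COc1ccc(C=O)cc1OC | starting material
5 | aldol adduct, racemic 1-(3-geranyl-2,6-dihydroxy-4-methoxyphenyl)-3-(3,4-dimethoxyphenyl)-3-hydroxypropan-1-one (not isolated) | COc1ccc(C(O)CC(=O)c2c(O)cc(OC)c(C/C=C(\C)CCC=C(C)C)c2O)cc1OC | intermediate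
6 | (2E)-1-{3-[(2E)-3,7-dimethylocta-2,6-dien-1-yl]-2,6-dihydroxy-4-methoxyphenyl}-3-(3,4-dimethoxyphenyl)prop-2-en-1-one | COc1ccc(/C=C/C(=O)c2c(O)cc(OC)c(C/C=C(\C)CCC=C(C)C)c2O)cc1OC | intermediate
7 | (2S)-2-(3,4-dimethoxyphenyl)-6-[(2E)-3,7-dimethylocta-2,6-dien-1-yl]-5-hydroxy-7-methoxy-2,3-dihydro-4H-chromen-4-one | COc1ccc([C@@H]2CC(=O)c3c(cc(OC)c(C/C=C(\C)CCC=C(C)C)c3O)O2)cc1OC | target

## Step count and risks
Total step count: 3. Longest linear sequence: 3.

**Most likely to fail, first: step 3.**
- Risk: the catalyst may not separate the two phenols well enough, which would give the 8-geranyl regioisomer. Uncatalysed closure may also erode the ee.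
- Fallback: it sets out from 1 and 4, comes back at 7, and moves the geranyl transfer behind the ring closure, which is the order of events in the plant.
- Condensing 1 with 4 (KOH, EtOH, rt, then cold dilute HCl) gives the symmetrical (E)-2',6'-dihydroxy-3,4,4'-trimethoxychalcone F1. Its two phenols are equivalent, so the appropriate pseudoenantiomer of the same thiourea catalyst only has to choose the face.
- The crystalline (2S)-5-hydroxy-7,3',4'-trimethoxyflavanone F2 that results is raised to full enantiopurity by recrystallisation.
- Base-free Mitsunobu etherification of the 5-OH with geraniol (PPh3, DIAD, THF, 0 °C to rt) gives (2S)-5-geranyloxy-7,3',4'-trimethoxyflavanone F3 without touching C2.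
- Montmorillonite K10 (acid-treated aluminosilicate clay, idealised Al2Si4O10(OH)2·nH2O) in CH2Cl2 at 0 °C then moves the geranyl group from O5 to the adjacent C6 by a tight-ion-pair [1,3] O-to-C shift. This delivers 7.

**Second: step 2.**
- Risk: the doubly deprotonated ketone may enolise too poorly, or the chalcone may partly close to racemic flavanone on work-up.
- Fallback: it sets out from 3 and comes back at 6.
- Both phenols are masked (NaH, MOMCl, DMF, 0 °C) to give 3'-geranyl-4'-methoxy-2',6'-bis(methoxymethoxy)acetophenone F4.
- F4 condenses readily with 4 (KOH, EtOH, rt, then cold dilute HCl) to give (E)-3'-geranyl-3,4,4'-trimethoxy-2',6'-bis(methoxymethoxy)chalcone F5. This compound cannot cyclise and can be purified at leisure.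
- Mild acetal exchange (HCl, MeOH, rt) then frees 6 just before step 3.

**Third: step 1.**
- Risk: O-alkylation and double alkylation may outrun mono-C-alkylation.
- Fallback: it sets out from 1 and 2 and comes back at 3.
- O-alkylation is made the deliberate reaction (K2CO3, DMF, rt; one phenol stays chelated and inert), giving 2'-geranyloxy-6'-hydroxy-4'-methoxyacetophenone F6.
- Montmorillonite K10 in CH2Cl2 at 0 °C then transfers the geranyl group from oxygen to carbon. The ortho and para migration termini of F6 lead to the same compound, so the rearrangement converges on 3 whichever position is reached.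

## Further compounds
F1 | step 3 | (E)-2',6'-dihydroxy-3,4,4'-trimethoxychalcone | COc1cc(O)c(C(=O)/C=C/c2ccc(OC)c(OC)c2)c(O)c1
F2 | step 3 | (2S)-5-hydroxy-7,3',4'-trimethoxyflavanone | COc1ccc([C@@H]2CC(=O)c3c(O)cc(OC)cc3O2)cc1OC
F3 | step 3 | (2S)-5-geranyloxy-7,3',4'-trimethoxyflavanone | COc1ccc([C@@H]2CC(=O)c3c(OC/C=C(\C)CCC=C(C)C)cc(OC)cc3O2)cc1OC
F4 | step 2 | 3'-geranyl-4'-methoxy-2',6'-bis(methoxymethoxy)acetophenone | CC(=O)c1c(OCOC)cc(OC)c(C/C=C(\C)CCC=C(C)C)c1OCOC
F5 | step 2 | (E)-3'-geranyl-3,4,4'-trimethoxy-2',6'-bis(methoxymethoxy)chalcone | COCOc1cc(OC)c(C/C=C(\C)CCC=C(C)C)c(OCOC)c1C(=O)/C=C/c1ccc(OC)c(OC)c1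
F6 | step 1 | 2'-geranyloxy-6'-hydroxy-4'-methoxyacetophenone | CC(=O)c1c(O)cc(OC)cc1OC/C=C(\C)CCC=C(C)C
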